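A direct plan would add a hydroxymethyl-anion equivalent twice to methyl 2-hydroxy-4-methylbenzoate A1 to give the prochiral triol A2, would have a lipase acylate one of its two enantiotopic CH2OH groups to the mono-isobutyrate A3, and would then esterify the last primary hydroxyl with an activated (S)-2-methylbutanoate. Its weakest steps would be:
- the double addition, because a silylmethyl carbanion would have to add twice to an ester beside a free phenol, without enolisation or Peterson elimination;
- the desymmetrisation, because the sense and level of enzymatic selection on a tertiary benzylic carbinol would be unpredictable, and 1,3-acyl migration in A3 would racemise it;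
- the last acylation, because a neopentyl-type alcohol and an α-branched acyl donor would both be poor lipase substrates.

The route rests on the bond between ring carbon C-1 and the carbinol carbon, made by electrophilic substitution of m-cresol itself. The free hydroxyl that ends up at C-2 serves as director: bound to a chiral titanium binaphtholate it delivers its ortho carbon (para to the methyl group) to the keto group of an acyloxypyruvate. This single operation joins ring and side chain, places the phenol, sets the fully substituted carbinol centre and leaves its two arms at different oxidation levels, with the homochiral 2-methylbutanoate already in place. No hydroxymethyl anion, no prochiral triol and no enzyme that must tell two like arms apart are needed.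

Key step: step 2

Assumption: BINOL is used as the enantiomer that leaves the Si face of the titanium-bound keto group of 4 open.

Step 1
Reactants: 1 (2S)-2-methylbutanoic acid; 2 ethyl 3-bromo-2-oxopropanoate (ethyl bromopyruvate)
Product: 4 ethyl 3-{[(2S)-2-methylbutanoyl]oxy}-2-oxopropanoate, via caesium carboxylate 3 (not isolated)
Conditions: 1 (1.05 equiv), Cs2CO3 (0.53 equiv), MeCN, rt; then 2, 0 °C → rt
Reagents that add atoms: none
Why: SN2 O-alkylation of a carboxylate by an α-bromo ketone, whose halide is activated by the adjacent keto group; the carboxyl group of 1 is never activated, so its α-stereocentre cannot epimerise, and no new stereocentre is formed.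

Step 2
Reactants: 4 ethyl 3-{[(2S)-2-methylbutanoyl]oxy}-2-oxopropanoate; 5 3-methylphenol (m-cresol)
Product: 7 ethyl (2R)-2-hydroxy-2-(2-hydroxy-4-methylphenyl)-3-{[(2S)-2-methylbutanoyl]oxy}propanoate, via cyclohexadienone tautomer 6 (not isolated)
Conditions: Ti(OiPr)4 (10 mol %), BINOL (20 mol %, the antipode that furnishes the R carbinol centre), 4 Å MS, toluene, rt; then 5 (1.5 equiv) and 4, 0 °C → rt; cold pH 7 buffer work-up
Reagents that add atoms: none
Why: Chelation-controlled Friedel–Crafts hydroxyalkylation: m-cresol exchanges onto the tetravalent titanium binaphtholate to give an aryloxytitanium species, keto ester 4 binds the same metal through its keto and ester carbonyls, and ortho carbon C-6 of the aryloxide attacks the keto carbon through a six-membered cyclic transition state to give dienone 6, which tautomerises to phenol 7. The closest known reaction type is the ortho-specific hydroxyalkylation of titanium and magnesium phenoxides with glyoxylates and pyruvates, including its enantioselective variants under chiral binaphtholate control. No ring is closed. The one new stereocentre (R) is set by the C2-symmetric binaphtholate, which leaves the Si face of the chelated keto group open. The step needs ortho- and not para-attack, secured by the titanium bridge between phenoxide oxygen and carbonyl, and attack at C-6 and not C-2, secured by the methyl group that flanks C-2. Because the two arms of the new centre differ in oxidation level (CO2Et against CH2O-acyl), its configuration cannot be lost by acyl migration.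

Step 3
Reactants: 7 ethyl (2R)-2-hydroxy-2-(2-hydroxy-4-methylphenyl)-3-{[(2S)-2-methylbutanoyl]oxy}propanoate; 8 benzyl bromide
Product: 9 ethyl (2R)-2-[2-(benzyloxy)-4-methylphenyl]-2-hydroxy-3-{[(2S)-2-methylbutanoyl]oxy}propanoate
Conditions: 8 (1.1 equiv), K2CO3 (1.5 equiv), acetone, rt
Reagents that add atoms: none
Why: Williamson ether synthesis in which carbonate deprotonates only the phenol (the tertiary alcohol and both esters are inert to anhydrous K2CO3 at room temperature), so that the phenol is masked before any primary alcohol exists in the molecule; no stereocentre is touched.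

Step 4
Reactants: 9 ethyl (2R)-2-[2-(benzyloxy)-4-methylphenyl]-2-hydroxy-3-{[(2S)-2-methylbutanoyl]oxy}propanoate
Product: 10 (2S)-2-[2-(benzyloxy)-4-methylphenyl]-2,3-dihydroxypropyl (2S)-2-methylbutanoate
Conditions: BH3·SMe2 (2.0 equiv), NaBH4 (5 mol %), THF, 0 °C → rt; MeOH quench at 0 °C, evaporate; crude 10 used at once
Reagents that add atoms: none
Why: Hydroxyl-directed borane reduction of an α-hydroxy ester: the tertiary hydroxyl forms an alkoxyborane that, activated by borohydride, should deliver hydride through a five-membered cyclic transition state to the neighbouring ethyl ester only, while the 2-methylbutanoate (reachable only through a seven-membered one) and the benzyl ether are left; the carbinol centre is untouched and its descriptor changes from R to S only because CO2Et becomes CH2OH.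

Step 5
Reactants: 10 (2S)-2-[2-(benzyloxy)-4-methylphenyl]-2,3-dihydroxypropyl (2S)-2-methylbutanoate; 11 2-methylpropanoic (isobutyric) anhydride
Product: 12 (2S)-2-[2-(benzyloxy)-4-methylphenyl]-2-hydroxy-3-[(2-methylpropanoyl)oxy]propyl (2S)-2-methylbutanoate
Conditions: 11 (1.2 equiv), Et3N (1.5 equiv), DMAP (5 mol %), CH2Cl2, 0 °C
Reagents that add atoms: none
Why: DMAP-catalysed acyl transfer from an anhydride to the only unhindered hydroxyl (the tertiary benzylic OH does not react and the phenol is masked, so no choice between like hydroxyls is asked for); acylating crude 10 at 0 °C should forestall 1,3-acyl migration, and the isobutyryl group has no stereocentre to lose.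

Step 6
Reactants: 12 (2S)-2-[2-(benzyloxy)-4-methylphenyl]-2-hydroxy-3-[(2-methylpropanoyl)oxy]propyl (2S)-2-methylbutanoate
Product: 13 (2S)-2-hydroxy-2-(2-hydroxy-4-methylphenyl)-3-[(2-methylpropanoyl)oxy]propyl (2S)-2-methylbutanoate
Conditions: H2 (1 atm), 10% Pd/C, EtOAc, rt
Reagents that add atoms: none
Why: Heterogeneous hydrogenolysis of an aryl benzyl ether under neutral conditions, which should leave both esters, the tertiary alcohol (deactivated by two β-acyloxy groups) and both stereocentres untouched and avoids the acid or base that would trigger acyl migration.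

Compound list
1 | (2S)-2-methylbutanoic acid | CC[C@H](C)C(=O)O | starting material
2 | ethyl 3-bromo-2-oxopropanoate (ethyl bromopyruvate) | CCOC(=O)C(=O)CBr | starting material
3 | caesium (2S)-2-methylbutanoate | CC[C@H](C)C(=O)[O-].[Cs+] | intermediate
4 | ethyl 3-{[(2S)-2-methylbutanoyl]oxy}-2-oxopropanoate | CC[C@H](C)C(=O)OCC(=O)C(=O)OCC | intermediate
5 | 3-methylphenol (m-cresol) | Cc1cccc(O)c1 | starting material
6 | ethyl (2R)-2-hydroxy-2-(4-methyl-6-oxocyclohexa-2,4-dien-1-yl)-3-{[(2S)-2-methylbutanoyl]oxy}propanoate (titanium-bound, ring C-1 unassigned) | CC[C@H](C)C(=O)OC[C@@](O)(C(=O)OCC)C1C=CC(C)=CC1=O | intermediate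
7 | ethyl (2R)-2-hydroxy-2-(2-hydroxy-4-methylphenyl)-3-{[(2S)-2-methylbutanoyl]oxy}propanoate | CC[C@H](C)C(=O)OC[C@@](O)(C(=O)OCC)c1ccc(C)cc1O | intermediate
8 | benzyl bromide | BrCc1ccccc1 | starting material
9 | ethyl (2R)-2-[2-(benzyloxy)-4-methylphenyl]-2-hydroxy-3-{[(2S)-2-methylbutanoyl]oxy}propanoate | CC[C@H](C)C(=O)OC[C@@](O)(C(=O)OCC)c1ccc(C)cc1OCc1ccccc1 | intermediate
10 | (2S)-2-[2-(benzyloxy)-4-methylphenyl]-2,3-dihydroxypropyl (2S)-2-methylbutanoate | CC[C@H](C)C(=O)OC[C@@](O)(CO)c1ccc(C)cc1OCc1ccccc1 | intermediate
11 | 2-methylpropanoic (isobutyric) anhydride | CC(C)C(=O)OC(=O)C(C)C | starting material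
12 | (2S)-2-[2-(benzyloxy)-4-methylphenyl]-2-hydroxy-3-[(2-methylpropanoyl)oxy]propyl (2S)-2-methylbutanoate | CC[C@H](C)C(=O)OC[C@@](O)(COC(=O)C(C)C)c1ccc(C)cc1OCc1ccccc1 | intermediate
13 | (2S)-2-hydroxy-2-(2-hydroxy-4-methylphenyl)-3-[(2-methylpropanoyl)oxy]propyl (2S)-2-methylbutanoate | CC[C@H](C)C(=O)OC[C@@](O)(COC(=O)C(C)C)c1ccc(C)cc1O | target

Total step count: 6. Longest linear sequence: 6.

Steps most likely to fail

Step 2. The catalyst may stop turning over because product 7, a chelating phenol and α-hydroxy ester, holds the titanium. Facial selectivity may be low, attack may occur para to the hydroxyl outside the chelate, or the product may lactonise with loss of ethanol. A minor C-2 epimer would be a diastereomer of 7 and could be removed by chromatography. The fallback sets out from keto ester 4 and uses the arene as a preformed, already protected nucleophile. Rhodium-catalysed enantioselective 1,2-addition of [2-(benzyloxy)-4-methylphenyl]boronic acid F1 to the keto group of 4 ([Rh(C2H4)2Cl]2, chiral diene ligand, KF, toluene/H2O, rt) would give the benzyl ether directly. It comes back to the route at 9, so that step 3 falls away.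

Step 4. Hydride delivery may not stay confined to the α-hydroxy ester, or the hindered tertiary hydroxy ester may react too slowly, so that the side-chain ester is attacked. In the product, 1,3-acyl migration between the two primary oxygens would erode the configurational purity of the carbinol centre. The fallback sets out from 7 and activates the carboxyl carbon instead of relying on direction by the hydroxyl. Acid-catalysed lactonisation (TsOH cat., toluene, 60 °C) would give [(3R)-3-hydroxy-6-methyl-2-oxo-2,3-dihydro-1-benzofuran-3-yl]methyl (2S)-2-methylbutanoate F2, whose aryl lactone is far more electrophilic than the side-chain ester. Zn(BH4)2 (Et2O/THF, 0 °C) would reduce only this lactone to (2S)-2,3-dihydroxy-2-(2-hydroxy-4-methylphenyl)propyl (2S)-2-methylbutanoate F3. Phenol-selective benzylation with 8 (K2CO3, acetone, 0 °C) would come back to the route at 10.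

Step 1. The base-sensitive bromo keto ester may condense with itself, and the enolisable, hydrate-prone product may be lost on isolation. The fallback sets out from acid 1 and builds the keto group by oxidation. Carbodiimide esterification (DCC, DMAP cat., CH2Cl2, 0 °C) of the primary hydroxyl of ethyl 2,3-dihydroxypropanoate F4 would give ethyl 2-hydroxy-3-{[(2S)-2-methylbutanoyl]oxy}propanoate F5. Dess–Martin oxidation of its secondary alcohol would come back to the route at 4.

Further compounds
F1 | step 2 | [2-(benzyloxy)-4-methylphenyl]boronic acid | Cc1ccc(B(O)O)c(OCc2ccccc2)c1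
F2 | step 4 | [(3R)-3-hydroxy-6-methyl-2-oxo-2,3-dihydro-1-benzofuran-3-yl]methyl (2S)-2-methylbutanoate | CC[C@H](C)C(=O)OC[C@@]1(O)C(=O)Oc2cc(C)ccc21
F3 | step 4 | (2S)-2,3-dihydroxy-2-(2-hydroxy-4-methylphenyl)propyl (2S)-2-methylbutanoate | CC[C@H](C)C(=O)OC[C@@](O)(CO)c1ccc(C)cc1O
F4 | step 1 | ethyl 2,3-dihydroxypropanoate (racemic) | CCOC(=O)C(O)CO
F5 | step 1 | ethyl 2-hydroxy-3-{[(2S)-2-methylbutanoyl]oxy}propanoate (both C-2 epimers) | CC[C@H](C)C(=O)OCC(O)C(=O)OCC
A1 | direct plan | methyl 2-hydroxy-4-methylbenzoate | COC(=O)c1ccc(C)cc1O
A2 | direct plan | 2-(2-hydroxy-4-methylphenyl)propane-1,2,3-triol | OCC(O)(CO)c1ccc(C)cc1O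
A3 | direct plan | (2R)-2,3-dihydroxy-2-(2-hydroxy-4-methylphenyl)propyl 2-methylpropanoate | OC[C@@](O)(COC(=O)C(C)C)c1ccc(C)cc1O
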